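Amounts first: the flasks below differ in free monomer and in time, and hold the same protic impurity, initiator and stray impurity.

in all of them: initiator 12 mM; stray impurity 1.3 mM
- south-west: free monomer 0.45 M; protic impurity 0.85 M; run made earlier
- west: free monomer 2.5 M; protic impurity 0.85 M; run made earlier
- Tuesday's: free monomer 1.7 M; protic impurity 0.850 M; time 30 h
- Sunday's: free monomer 0.40 M; protic impurity 0.850 M; time 30 h

- south-west (time / h: monomer in chains / %, free monomer / %): 2.00: 0.8, 91.1; 4.00: 1.5, 83.1; 6.00: 4.2, 74.9; 8.00: 6.6, 67.6; 10.0: 9.4, 60.1; 12.0: 11.3, 53.4; 15.0: 15.3, 44.0
- west (time / h: monomer in chains / %, free monomer / %): 2.00: 3.5, 90.2; 4.00: 9.5, 77.8; 6.00: 18.1, 65.7; 8.00: 26.6, 54.9; 10.0: 35.2, 44.9; 12.0: 43.4, 35.1; 15.0: 52.3, 25.6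

(standard deviation of a reading: 0.5 percentage points)

- the average divides the monomer in chains by the number of chains begun, living and dead together
- the earlier runs do not show the number of chains; that part of a forecast is a guess

- which of the two ends with the longer chains by the average number of monomer units in a chain (chains begun, living or dead) ("neither" if they lie within 10%) (Tuesday's / Sunday's / neither)
- average number of monomer units in a chain (chains begun, living or dead) at the end, Tuesday's
- average number of monomer units in a chain (chains begun, living or dead) at the end, Sunday's

I take as clock the exposure, ∫[free monomer]dt. If each route of consumption is first order in free monomer, the amount consumed follows exposure and not the charge, at fixed protic impurity, initiator and stray impurity. The readings test this. By its reading at 15.0 h, the south-west run has exposure 285 M·min and has consumed 0.252 M. The west run reaches 285 M·min by 2.00 h and has consumed 0.245 M.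

So, at these charges of protic impurity, initiator and stray impurity, a smaller charge of free monomer behaves like a west run cut short. I define the stopping exposure as the exposure at which the west run has consumed that flask's whole charge. Interpolating the west readings, Tuesday's gives 1250 M·min. Sunday's, nearly the south-west flask, gives 416 M·min.

Between 6.00 h and 12.0 h, monomer in chains in the west run grows by a factor 2.40, and the squared exposure by 2.59. I read this as chains begun rising with exposure, so mean length rises with exposure too. The absolute length stays a guess, but I commit to Tuesday's being longer, by a factor near 3.00. The factor should be somewhat larger at 30 h: near its stop, the pseudo-first-order loss read from the west run is 0.105 h⁻¹ for Tuesday's and 0.0739 h⁻¹ for Sunday's, so Sunday's lags further behind its stop.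

The forecast says Tuesday's, with 250 against 75, on the ground that “Chains begun scale roughly with ∫[M]dt”. The simulation gives Tuesday's, with 231 against 65.9.

    free monomer + initiator → living end + monomer in chains (k = 0.0280 M⁻¹ h⁻¹)
    free monomer + living end → monomer in chains + living end, rate k2*[living end]*[free monomer] (k = 21.0 M⁻¹ h⁻¹)
    initiator + stray impurity → spent initiator (k = 3100 M⁻¹ h⁻¹)
    protic impurity + free monomer → quenched substrate (k = 0.0500 M⁻¹ h⁻¹)

The difference in concentration of free monomer is the main reason for the shorter chains of Sunday's flask: with that difference taken away, so that Sunday's flask holds Tuesday's free monomer, it gives 231, not 65.9. With 21 M⁻¹ h⁻¹, Tuesday's 231 is about half of the growth constant times 1250 M·min, as for chains begun evenly along the exposure. For the neighbour, Tuesday's with 0.68 M of free monomer, the west readings give a stopping exposure of 631 M·min, hence a length near 110. The computed length there is 106, with 13% of its free monomer still present at 30 h.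

The numbers in the tables come from a simulation for an exercise, noise included.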